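**Plan**

1. Numbering (eudesmane): ring A = C1–C5 and C10, ring B = C5–C10; C3 angelate, C4 methyl and acetate, C7 isopropyl, C8 ketone, C10 methyl; the ring fusion is cis (H5 and the C10 methyl on one face, called β).
2. Retrosynthesis: both esters come off last; the C3/C4 diol goes back through an epoxy alcohol, an allylic alcohol and an enone to a C4 ketone; ring B is then cut at C5–C6 and C8–C9, which frees 2-isopropylacryloyl chloride (C6–C7–C8) and a ring A piece.
3. Enabling feature: C5 and C9 both sit on the quaternary C10 and C5 is α to the C4 carbonyl, so the ring A piece is a cyclopropyl ketone (three-membered ring C5–C10–C9). Me3SiI opens its C5–C9 bond to a C4=C5 silyl enol ether and a C9 iodide, two donor carbons that the three-carbon bis-electrophile bridges.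
4. Forward: cyclopropane-fused ring A first, then ring B in one flask by acylation at C9 and Mukaiyama–Michael closure at C5, then C2=C3, the C4 methyl, the C3 oxygen and the two acyl groups.
5. Stereochemistry: a Corey–Bakshi–Shibata reduction sets C4–OH, which directs the cyclopropanation (C5, C10); C10 then enforces the cis fusion (C5), convex-face MeLi addition (C4), hydroxyl-directed epoxidation (C3) and equilibration (C7).

Key step: step 6

Assumption: 3-methyl-2-methylidenebutanoic acid (6) is taken as commercially available; it would otherwise be one Mannich-type methylenation with decarboxylation away from isopropylmalonic acid.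

Step 1
Reactants: 1 3-methylcyclohex-2-en-1-one
Product: 2 (1R)-3-methylcyclohex-2-en-1-ol
Conditions: (S)-Me-CBS oxazaborolidine (10 mol%), BH3·SMe2, THF, −20 °C
Reagents that add atoms: none
Why: Corey–Bakshi–Shibata reduction, in which the borane-activated oxazaborolidine binds the ketone with the alkenyl arm as the large group and delivers hydride to one carbonyl face, should set the C4 carbinol as (R), the single centre from which all others are relayed.

Step 2
Reactants: 2 (1R)-3-methylcyclohex-2-en-1-ol
Product: 3 (1S,2R,6R)-6-methylbicyclo[4.1.0]heptan-2-ol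
Conditions: Et2Zn, CH2I2, CH2Cl2, 0 °C
Reagents that add atoms: diiodomethane, ICI
Why: Hydroxyl-directed Simmons–Smith cyclopropanation, in which the zinc alkoxide delivers the CH2 group (the future C9) to the alkene face syn to oxygen, should set C5 and the quaternary C10 together.

Step 3
Reactants: 3 (1S,2R,6R)-6-methylbicyclo[4.1.0]heptan-2-ol
Product: 4 (1S,6R)-6-methylbicyclo[4.1.0]heptan-2-one
Conditions: Dess–Martin periodinane, CH2Cl2, rt
Reagents that add atoms: none
Why: Dess–Martin oxidation of the secondary carbinol should give the cyclopropyl ketone without opening the ring, the C4 centre being given up after it has done its relay work.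

Step 4
Reactants: 4 (1S,6R)-6-methylbicyclo[4.1.0]heptan-2-one
Product: 5 {[(3S)-3-(iodomethyl)-3-methylcyclohex-1-en-1-yl]oxy}trimethylsilane
Conditions: Me3SiI, CH2Cl2, −40 to 0 °C; used crude
Reagents that add atoms: iodotrimethylsilane, C[Si](C)(C)I
Why: Silyl-assisted homoconjugate ring opening, in which O-silylation activates the cyclopropyl ketone and iodide attacks the unhindered CH2 (C9) with cleavage of the exocyclic C5–C9 bond that is aligned with the carbonyl π system, should leave C10 untouched and the enol ether regiodefined at C4=C5.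

Step 5
Reactants: 6 3-methyl-2-methylidenebutanoic acid
Product: 7 3-methyl-2-methylidenebutanoyl chloride
Conditions: (COCl)2, DMF (cat.), CH2Cl2, 0 °C to rt
Reagents that add atoms: oxalyl chloride, O=C(Cl)C(=O)Cl
Why: Acid chloride formation through the Vilsmeier-type chloroiminium catalyst should be clean because the acid has no α-hydrogen and cannot form a ketene.

Step 6
Reactants: 5 {[(3S)-3-(iodomethyl)-3-methylcyclohex-1-en-1-yl]oxy}trimethylsilane; 7 3-methyl-2-methylidenebutanoyl chloride
Product: 10 (4aR,8aS)-6-[(tert-butyldimethylsilyl)oxy]-4a-methyl-7-(propan-2-yl)-3,4,4a,5,8,8a-hexahydronaphthalen-1(2H)-one, via alkylzinc iodide 8 (not isolated), via enone 9 (not isolated)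
Conditions: Zn dust, LiCl, THF, 40 °C; then 7, Pd(PPh3)4 (5 mol%), 0 °C to rt; then CH2Cl2, t-BuMe2SiOTf, −78 to −40 °C; Et3N
Reagents that add atoms: tert-butyldimethylsilyl trifluoromethanesulfonate, CC(C)(C)[Si](C)(C)OS(=O)(=O)C(F)(F)F
Why: Zinc inserts into the neopentyl-type C9–I bond to give alkylzinc 8, which has no β-hydrogen, and palladium-catalysed acylation with 7 (oxidative addition of the acid chloride to zerovalent palladium, transmetalation, reductive elimination) forms C8–C9 and gives enone 9; t-BuMe2SiOTf then O-silylates the enone to a siloxyallyl cation whose CH2 terminus (C6) is captured by the C4=C5 silyl enol ether, forming C5–C6 with loss of Me3SiOTf. The closest known reaction types are the Negishi acylation of alkylzinc halides with enoyl chlorides and the silyl-triflate-mediated Mukaiyama–Michael addition, run here in one flask as a (3+3) annulation in which the unit C6–C7–C8 takes the place of the C5–C9 bond of the former cyclopropane. Ring B closes in a 6-endo-trig Michael mode, the whole enone lying inside the new ring as in the second step of a double Michael addition to a divinyl ketone. The only new stereocentre, C5, is controlled by C10: C9 leaves C10 through an equatorial bond and C6 must attack the enol ether axially from the face that carries C9, so only the cis-fused decalin should form, the cyclopropane bond being replaced with retention at C5, while C7 stays sp2. The step needs acylation at zinc before any reaction of the enol ether (secured by palladium catalysis and the inertness of alkylzincs toward enones), a Michael donor fixed at C5 and not C3 (secured by the preformed enol ether and by the tether, which C3 cannot close), and a masked C8 carbonyl in the product (secured by silyl transfer to the new enolate).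

Step 7
Reactants: 10 (4aR,8aS)-6-[(tert-butyldimethylsilyl)oxy]-4a-methyl-7-(propan-2-yl)-3,4,4a,5,8,8a-hexahydronaphthalen-1(2H)-one
Product: 11 (4aR,8aS)-6-[(tert-butyldimethylsilyl)oxy]-4a-methyl-7-(propan-2-yl)-4a,5,8,8a-tetrahydronaphthalen-1(4H)-one
Conditions: LDA, THF, −78 °C; then N-tert-butylbenzenesulfinimidoyl chloride, −78 °C
Reagents that add atoms: none
Why: One-pot ketone dehydrogenation, in which LDA removes a C3 hydrogen kinetically (C5 is a hindered methine), the enolate is sulfinylated at sulfur and the adduct undergoes syn-elimination at low temperature, should give the C2=C3 enone and leave the hindered tetrasubstituted silyl enol ether untouched.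

Step 8
Reactants: 11 (4aR,8aS)-6-[(tert-butyldimethylsilyl)oxy]-4a-methyl-7-(propan-2-yl)-4a,5,8,8a-tetrahydronaphthalen-1(4H)-one
Product: 12 (1R,4aR,8aS)-6-[(tert-butyldimethylsilyl)oxy]-1,4a-dimethyl-7-(propan-2-yl)-1,4,4a,5,8,8a-hexahydronaphthalen-1-ol
Conditions: MeLi, CeCl3, THF, −78 °C
Reagents that add atoms: methyllithium, [Li]C
Why: 1,2-Addition of the organocerium reagent to the enone should occur on the convex face of the cis-fused bicycle, the face that carries H5 and the C10 methyl and is remote from C6 and C9, which sets C4 with the methyl β and the hydroxyl α.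

Step 9
Reactants: 12 (1R,4aR,8aS)-6-[(tert-butyldimethylsilyl)oxy]-1,4a-dimethyl-7-(propan-2-yl)-1,4,4a,5,8,8a-hexahydronaphthalen-1-ol
Product: 13 (2R,3R,4S,5S,10R)-8-[(tert-butyldimethylsilyl)oxy]-2,3-epoxy-5βH-eudesm-7-en-4-ol
Conditions: VO(acac)2 (cat.), t-BuOOH, CH2Cl2, 0 °C to rt
Reagents that add atoms: tert-butyl hydroperoxide, CC(C)(C)OO
Why: Vanadium-catalysed hydroxyl-directed epoxidation, in which the bound tertiary allylic alkoxide delivers the peroxide oxygen to the alkene face syn to itself, should set the C3–O bond cis to the C4–O bond and leave the undirected, hindered enol ether alone.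

Step 10
Reactants: 13 (2R,3R,4S,5S,10R)-8-[(tert-butyldimethylsilyl)oxy]-2,3-epoxy-5βH-eudesm-7-en-4-ol
Product: 15 (3R,4S,5S,7R,10R)-3,4-dihydroxy-5βH-eudesman-8-one, via silyl enol ether diol 14 (not isolated)
Conditions: i-Bu2AlH, CH2Cl2, −78 to 0 °C; then 1 M HCl, THF, 0 °C; then K2CO3, MeOH, rt
Reagents that add atoms: none
Why: Regioselective hydride opening of a 2,3-epoxy alcohol in the 1,2-diol mode should put hydride on the less hindered C2, remote from the quaternary carbinol, so that oxygen stays on C3, after which acid hydrolyses the silyl enol ether and base equilibrates C7 to the equatorial isopropyl epimer, the ring conformation being fixed by the need to keep the C4 and C10 methyl groups out of a 1,3-diaxial contact.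

Step 11
Reactants: 15 (3R,4S,5S,7R,10R)-3,4-dihydroxy-5βH-eudesman-8-one; 16 (2Z)-2-methylbut-2-enoic acid (angelic acid)
Product: 18 (3R,4S,5S,7R,10R)-3-(angeloyloxy)-4-hydroxy-5βH-eudesman-8-one, via mixed anhydride 17 (not isolated)
Conditions: 2,4,6-Cl3C6H2COCl, Et3N, toluene, rt; then 15, 80 °C
Reagents that add atoms: none
Why: Yamaguchi-type mixed anhydride acylation without a nucleophilic catalyst should esterify the secondary equatorial C3 hydroxyl and not the hindered tertiary C4 hydroxyl, and the absence of a conjugate-adding catalyst should keep the (Z)-alkene from isomerising to the tiglate.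

Step 12
Reactants: 18 (3R,4S,5S,7R,10R)-3-(angeloyloxy)-4-hydroxy-5βH-eudesman-8-one
Product: 19 (3R,4S,5S,7R,10R)-4-acetoxy-3-(angeloyloxy)-5βH-eudesman-8-one
Conditions: Ac2O, Me3SiOTf (cat.), CH2Cl2, −20 °C
Reagents that add atoms: acetic anhydride, CC(=O)OC(C)=O
Why: Silyl-triflate-catalysed acetylation, through the strongly electrophilic acetylating species formed from Ac2O, should esterify the hindered tertiary axial hydroxyl at low temperature, where neither migration of the neighbouring angelate nor its (Z) to (E) isomerisation is expected.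

**Compound list**

1 | 3-methylcyclohex-2-en-1-one | CC1=CC(=O)CCC1 | starting material
2 | (1R)-3-methylcyclohex-2-en-1-ol | CC1=C[C@H](O)CCC1 | intermediate
3 | (1S,2R,6R)-6-methylbicyclo[4.1.0]heptan-2-ol (hydroxyl cis to the cyclopropane CH2) | O[C@@H]1CCC[C@]2(C)C[C@H]12 | intermediate
4 | (1S,6R)-6-methylbicyclo[4.1.0]heptan-2-one | O=C1CCC[C@]2(C)C[C@H]12 | intermediate
5 | {[(3S)-3-(iodomethyl)-3-methylcyclohex-1-en-1-yl]oxy}trimethylsilane | C[Si](C)(C)OC1=C[C@@](C)(CI)CCC1 | intermediate
6 | 3-methyl-2-methylidenebutanoic acid (2-isopropylacrylic acid) | C=C(C(C)C)C(=O)O | starting material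
7 | 3-methyl-2-methylidenebutanoyl chloride | C=C(C(C)C)C(=O)Cl | intermediate
8 | iodo({(1S)-1-methyl-3-[(trimethylsilyl)oxy]cyclohex-2-en-1-yl}methyl)zinc | C[Si](C)(C)OC1=C[C@@](C)(C[Zn]I)CCC1 | intermediate
9 | 4-methyl-3-methylidene-1-{(1R)-1-methyl-3-[(trimethylsilyl)oxy]cyclohex-2-en-1-yl}pentan-2-one | C[Si](C)(C)OC1=C[C@@](C)(CC(=O)C(=C)C(C)C)CCC1 | intermediate
10 | (4aR,8aS)-6-[(tert-butyldimethylsilyl)oxy]-4a-methyl-7-(propan-2-yl)-3,4,4a,5,8,8a-hexahydronaphthalen-1(2H)-one (cis-fused) | O=C1CCC[C@]2(C)CC(O[Si](C)(C)C(C)(C)C)=C(C(C)C)C[C@H]12 | intermediate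
11 | (4aR,8aS)-6-[(tert-butyldimethylsilyl)oxy]-4a-methyl-7-(propan-2-yl)-4a,5,8,8a-tetrahydronaphthalen-1(4H)-one | O=C1C=CC[C@]2(C)CC(O[Si](C)(C)C(C)(C)C)=C(C(C)C)C[C@H]12 | intermediate
12 | (1R,4aR,8aS)-6-[(tert-butyldimethylsilyl)oxy]-1,4a-dimethyl-7-(propan-2-yl)-1,4,4a,5,8,8a-hexahydronaphthalen-1-ol | O[C@]1(C)C=CC[C@]2(C)CC(O[Si](C)(C)C(C)(C)C)=C(C(C)C)C[C@H]12 | intermediate
13 | (2R,3R,4S,5S,10R)-8-[(tert-butyldimethylsilyl)oxy]-2,3-epoxy-5βH-eudesm-7-en-4-ol (epoxide and hydroxyl both α) | O[C@]1(C)[C@@H]2O[C@@H]2C[C@]3(C)CC(O[Si](C)(C)C(C)(C)C)=C(C(C)C)C[C@H]13 | intermediate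
14 | (3R,4S,5S,10R)-8-[(tert-butyldimethylsilyl)oxy]-5βH-eudesm-7-ene-3,4-diol | O[C@@H]1CC[C@]2(C)CC(O[Si](C)(C)C(C)(C)C)=C(C(C)C)C[C@@H]2[C@]1(C)O | intermediate
15 | (3R,4S,5S,7R,10R)-3,4-dihydroxy-5βH-eudesman-8-one | O[C@@H]1CC[C@]2(C)CC(=O)[C@@H](C(C)C)C[C@@H]2[C@]1(C)O | intermediate
16 | (2Z)-2-methylbut-2-enoic acid (angelic acid) | C/C=C(/C)C(=O)O | starting material
17 | (2Z)-2-methylbut-2-enoic 2,4,6-trichlorobenzoic anhydride | C/C=C(/C)C(=O)OC(=O)c1c(Cl)cc(Cl)cc1Cl | intermediate
18 | (3R,4S,5S,7R,10R)-3-(angeloyloxy)-4-hydroxy-5βH-eudesman-8-one | C/C=C(/C)C(=O)O[C@@H]1CC[C@]2(C)CC(=O)[C@@H](C(C)C)C[C@@H]2[C@]1(C)O | intermediate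
19 | (3R,4S,5S,7R,10R)-4-acetoxy-3-(angeloyloxy)-5βH-eudesman-8-one, that is (1S,2R,4aR,7R,8aS)-1-acetoxy-1,4a-dimethyl-6-oxo-7-(propan-2-yl)decahydronaphthalen-2-yl (2Z)-2-methylbut-2-enoate | C/C=C(/C)C(=O)O[C@@H]1CC[C@]2(C)CC(=O)[C@@H](C(C)C)C[C@@H]2[C@]1(C)OC(C)=O | target

Total steps: 12. Longest linear sequence: 11 steps (steps 1–4 and 6–12, from 1 to 19).

**Steps most likely to fail**

Step 6 (key step). The silyl enol ether may be lost during zinc insertion or acylation, or the 6-endo closure may be slow enough for the siloxyallyl cation to oligomerise or add halide. Fallback, from 5 back to 10: the annulation is taken apart and the ring-closing event is changed from a cationic silyl-transfer addition to an anionic one. The first two stages of step 6 are run alone and 9 is isolated by non-aqueous filtration. (Me2N)3S+ Me3SiF2− in THF at −78 °C should then free the regiodefined C5 enolate, which should add to the enone in the same axial, cis-selective sense. The C8 enolate so formed is silylated with t-BuMe2SiCl to give 10. No compound outside the list is made (F0).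

Step 4. The ring may open in a cation-like manner at the tertiary C10, with cleavage of the ring-fusion bond C5–C10 and ring enlargement, in place of the exocyclic C5–C9 bond. Fallback, from 4 back to 8: a purely nucleophilic opening. PhSeNa with 18-crown-6 in THF should attack the unhindered CH2 in an SN2 sense, and trapping of the enolate with Me3SiCl should give trimethyl({(3S)-3-methyl-3-[(phenylselanyl)methyl]cyclohex-1-en-1-yl}oxy)silane F1. Reductive lithiation of the C–Se bond with lithium 4,4′-di-tert-butylbiphenylide at −78 °C should give ({(1S)-1-methyl-3-[(trimethylsilyl)oxy]cyclohex-2-en-1-yl}methyl)lithium F2. ZnI2 turns F2 into 8, which enters step 6 at its acylation stage.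

Step 12. The angeloyl group may migrate to the tertiary oxygen through a cyclic ortho ester, or the tertiary hydroxyl may be lost under the Lewis acid, before acetylation is complete. Fallback, from 15 to 19: the order of the two acylations is reversed and no tertiary alcohol is acylated. Trimethyl orthoacetate and pyridinium p-toluenesulfonate should turn diol 15 into the cyclic methyl orthoacetate (3R,4S,5S,7R,10R)-3,4-O-(1-methoxyethylidene)-3,4-dihydroxy-5βH-eudesman-8-one F3. Aqueous acetic acid should open it under kinetic control to the axial ester, the tertiary acetate with a free equatorial C3 hydroxyl, (3R,4S,5S,7R,10R)-4-acetoxy-3-hydroxy-5βH-eudesman-8-one F4. Angeloylation of F4 with mixed anhydride 17 as in step 11 should give 19.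

Further compounds
F0 | step 6 | none | none
F1 | step 4 | trimethyl({(3S)-3-methyl-3-[(phenylselanyl)methyl]cyclohex-1-en-1-yl}oxy)silane | C[Si](C)(C)OC1=C[C@@](C)(C[Se]c2ccccc2)CCC1
F2 | step 4 | ({(1S)-1-methyl-3-[(trimethylsilyl)oxy]cyclohex-2-en-1-yl}methyl)lithium | C[Si](C)(C)OC1=C[C@@](C)(C[Li])CCC1
F3 | step 12 | (3R,4S,5S,7R,10R)-3,4-O-(1-methoxyethylidene)-3,4-dihydroxy-5βH-eudesman-8-one | COC1(C)O[C@@H]2CC[C@]3(C)CC(=O)[C@@H](C(C)C)C[C@@H]3[C@]2(C)O1
F4 | step 12 | (3R,4S,5S,7R,10R)-4-acetoxy-3-hydroxy-5βH-eudesman-8-one | O[C@@H]1CC[C@]2(C)CC(=O)[C@@H](C(C)C)C[C@@H]2[C@]1(C)OC(C)=O
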